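Start with the closed flask: midnight has the same recipe as the zeta run, so your quick number lies in the zeta table, and I share your hunch that charging everything at once wins.

| flask | starting material | coupling partner | protic impurity | remark | time |
|---|---|---|---|---|---|
| zeta | 0.24 M | 0.264 M | 0.048 M | run made earlier |  |
| alpha | 0.24 M | 0.264 M | 0.024 M | run made earlier |  |
| gamma | 0.24 M | 0.264 M | 0.036 M | run made earlier |  |
| spring | 0.24 M | 0.264 M | 0.0480 M | a single well-mixed tank run continuously and read at steady state, 20 h in it on average |  |
| autumn | 0.24 M | 0.264 M (fed, over 20.0 h) | 0.0480 M | a stirred flask in which coupling partner is dosed at a steady rate over 20.0 h without added volume, worked up at 20 h | 20 h |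
| midnight | 0.24 M | 0.264 M | 0.0480 M | a closed flask charged with all of it at once and left for 20 h | 20 h |
| dawn | 0.24 M (fed, over 20.0 h) | 0.264 M | 0.0480 M | a stirred flask in which starting material is dosed at a steady rate over 20.0 h without added volume, worked up at 20 h | 20 h |

| run | time / h | target / % |
|---|---|---|
| zeta | 1.50 | 57.4 |
| zeta | 3.00 | 77.6 |
| zeta | 6.00 | 88.2 |
| zeta | 10.0 | 89.3 |
| zeta | 20.0 | 93.1 |
| alpha | 1.33 | 54.0 |
| alpha | 4.00 | 83.7 |
| alpha | 8.00 | 91.5 |
| alpha | 12.0 | 92.5 |
| alpha | 15.0 | 94.0 |
| gamma | 1.33 | 53.6 |
| gamma | 4.00 | 80.9 |
| gamma | 8.00 | 91.7 |
| gamma | 12.0 | 94.4 |
| gamma | 15.0 | 94.6 |

(standard deviation of a reading: 1 percentage point)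

- the set-up with the highest amount of target at the outlet or at the end, in percent of the starting material put in ("none" if the first two lie within 2 percentage points) (spring / autumn / midnight / dawn / none)
- amount of target at the outlet or at the end, in percent of the starting material put in, spring
- amount of target at the outlet or at the end, in percent of the starting material put in, autumn
- amount of target at the outlet or at the end, in percent of the starting material put in, midnight
- amount of target at the outlet or at the end, in percent of the starting material put in, dawn

- the stated concentrations are those of everything mixed, before any reaction; amounts are the same in each set-up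
- the feed brings no volume worth counting
- the earlier runs were made in a closed, stirred flask

Read the pace off the first zeta point, counting target as reacted starting material. With nearly equal charges, the rate follows c(starting material) times c(coupling partner), so each half-life runs longer than the one before: after n first half-lives, one part in n plus one remains. The zeta reading of 57.4% at 1.50 h gives a first half-life of 1.11 h.

Now count. Midnight's 20 h holds 18.0 of them, which leaves 5.27% and makes 94.7%. The last zeta reading says 93.1%, and that is my number for midnight.

For spring, balance feed against reaction in the tank. If x is the part left, one minus x equals n times x squared, with the same n, the average stay in the tank matching midnight's time. That gives x = 21.0%, so my spring is 79.0%. I have no count for the dosed flasks.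

The forecast picks midnight, with spring 77.5%, autumn 79%, midnight 91% and dawn 78%, and holds that “the impurity must be consuming partner”. My midnight stands higher than its number, and so does my spring.

Midnight gives 93.4%, the highest, with spring at 78.4%, dawn at 79.4% and autumn at 64.7%. Autumn is 14 percentage points below the forecast and at 20.0 h holds 33.2% of the starting material charged as homo dimer.

    starting material + coupling partner → intermediate + by-product (k = 6.07 M⁻¹ h⁻¹)
    intermediate → target (k = 2.02 h⁻¹)
    2 starting material → homo dimer (k = 0.173 M⁻¹ h⁻¹)
    coupling partner + protic impurity → quenched reagent (k = 1.78 M⁻¹ h⁻¹)

Now take the neighbouring flask, which is midnight with 0.16 M of coupling partner. Stretch the half-life to 1.67 h for the smaller charge, and 20 h holds 12.0 of them. So expect the partner to act as the limiting reagent at 0.667 equiv, with target stopping near 66.7%. In the neighbouring flask, 0% of the coupling partner charged remains, along with 21% of the starting material charged, and target reaches 61.4%.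

(All runs are calculated for substances that don't exist, noise included.)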